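Each ring (C1 gem-dimethyl, C2, C3, C4, C5 methyl-bearing, C6 chain-bearing) has a single stereocentre, C2, whose two carbon arms, ring carbon C3 and side-chain carbon Ca, differ only further out. Both arms are traced back to vinyl groups on an achiral triene ketone that already contains C1 to C6, Ca and Cb. One catalytic enantioselective ring-closing metathesis then forms the C3=C4 bond, closes the six-membered ring and sets C2 by choosing between the enantiotopic vinyl groups. The C6 ketone later directs C5 methylation and enol triflate formation; two C15 aldehydes are finally joined to a C10 bis-phosphonate.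

Key step: step 5

Remark (labels): ring atoms carry carotenoid numbers as above; Ca and Cb are the first and second carbons of the side chain on C2; the target is (2R,2'R) and all-E.
Remark (structures checked): ketone 12 is (5S) and the target is (2R) for the same spatial arrangement at C2, because the vinyl arm ranks below ring carbon C3 in 12 whereas the finished side chain ranks above it.
Remark (assumption): the sense of induction of the biphenolate catalyst for this all-carbon tether cannot be assigned safely by analogy; the ligand enantiomer is taken to be the one that delivers the (5S) ketone in a test run.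

Step 1
Reactants: 1 (2E)-penta-2,4-dien-1-ol; 2 2-methylpropanoyl chloride (isobutyryl chloride)
Product: 3 (2E)-penta-2,4-dien-1-yl 2-methylpropanoate
Conditions: Et3N, DMAP (cat.), CH2Cl2, 0 °C → rt
Reagents that add atoms: none
Why: Esterification of a primary allylic alcohol with an acid chloride under nucleophilic catalysis is reliable and leaves the diene untouched.

Step 2
Reactants: 3 (2E)-penta-2,4-dien-1-yl 2-methylpropanoate
Product: 7 3-ethenyl-2,2-dimethylpent-4-enoic acid, via lithium enolate 4 (not isolated), via silyl ketene acetal 5 (not isolated), via trimethylsilyl ester 6 (not isolated)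
Conditions: LiN(i-Pr)2, THF, −78 °C; Me3SiCl, −78 °C → 60 °C; then 1 M HCl
Reagents that add atoms: chlorotrimethylsilane, C[Si](C)(C)Cl (silicon of 5 and 6 only); LiN(i-Pr)2, [Li+].CC(C)[N-]C(C)C (lithium of 4 only)
Why: Ireland–Claisen rearrangement, in which the [3,3] shift of the silyl ketene acetal joins the isobutyrate α-carbon (future C1) to C3 of the pentadienyl unit (future C2) and leaves two vinyl groups on that carbon; no stereocentre arises because the ketene acetal carbon bears two methyl groups and the new methine bears two identical vinyl groups.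

Step 3
Reactants: 7 3-ethenyl-2,2-dimethylpent-4-enoic acid
Product: 9 3-ethenyl-N-methoxy-N,2,2-trimethylpent-4-enamide, via acid chloride 8 (not isolated)
Conditions: (COCl)2, DMF (cat.), CH2Cl2, 0 °C → rt; concentrate; MeNHOMe·HCl, Et3N, CH2Cl2, 0 °C → rt
Reagents that add atoms: N,O-dimethylhydroxylamine hydrochloride, CNOC.Cl; oxalyl chloride, O=C(Cl)C(=O)Cl (chlorine of 8 only)
Why: Acid chloride formation followed by N-acylation (Weinreb amide synthesis) works on α-quaternary acids, and the absence of strong base keeps the skipped diene out of conjugation.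

Step 4
Reactants: 9 3-ethenyl-N-methoxy-N,2,2-trimethylpent-4-enamide; 10 allylmagnesium bromide
Product: 11 6-ethenyl-5,5-dimethylocta-1,7-dien-4-one
Conditions: THF, −78 °C → −20 °C; cold aq NH4Cl
Reagents that add atoms: none
Why: Grignard addition to a Weinreb amide stops at the chelated tetrahedral adduct, so one allyl group is delivered even to this hindered carbonyl, and the cold, near-neutral quench keeps the allyl ketone from becoming a propenyl ketone; the trigonal C6 keeps the triene achiral.

Step 5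
Reactants: 11 6-ethenyl-5,5-dimethylocta-1,7-dien-4-one
Product: 12 (5S)-5-ethenyl-6,6-dimethylcyclohex-3-en-1-one
Conditions: Mo(N-2,6-i-Pr2C6H3)(CHCMe2Ph)[3,3'-di-tert-butyl-5,5',6,6'-tetramethylbiphenyl-2,2'-diolate] (hexavalent molybdenum, 5 mol %, the enantiomer that gives the (5S) ketone), C6H6 (0.05 M), 22 °C, N2, ethene vented
Reagents that add atoms: none
Why: Olefin metathesis: the alkylidene first exchanges with the unhindered allyl terminus, the new Mo=C4 alkylidene adds across one vinyl group on C2 to a molybdacyclobutane, and cycloreversion releases ethene and leaves the C3=C4 double bond. The closest known reaction type is the catalytic enantioselective desymmetrising ring-closing metathesis of trienes that carry two vinyl groups on one carbon, here run on a ketone-tethered all-carbon chain. The cyclohexene closes as the ring-closing metathesis of a 1,7-diene, helped by the gem-dimethyl group and by dilution, while the two vinyl groups cannot join each other because only a cyclopropene could result. C2 is set by catalyst control: the chiral biphenolate and the arylimido ligand make the two metallacyclobutanes that lead to the (5S) and (5R) rings diastereomeric, and the C1 gem-dimethyl group next to the prochiral carbon enlarges their difference. The step needs selection between enantiotopic vinyl groups and initiation at the allyl end only, the second being secured by the neopentyl-type shielding of both vinyl groups. The C6 carbonyl, flanked by a quaternary carbon, should resist carbonyl olefination, and a hydride-free molybdenum catalyst does not shift the β,γ-double bond or the skipped diene.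

Step 6
Reactants: 12 (5S)-5-ethenyl-6,6-dimethylcyclohex-3-en-1-one
Product: 13 (5R)-5-ethenyl-6,6-dimethylcyclohex-2-en-1-one
Conditions: DBU (10 mol %), CH2Cl2, rt
Reagents that add atoms: none
Why: Base-mediated double-bond isomerisation through the dienolate moves the ring alkene from C3=C4 to C4=C5, the thermodynamic conjugated position, while the C2–H is not vinylogous to the carbonyl and stays untouched (the descriptor changes only because C3 becomes saturated).

Step 7
Reactants: 13 (5R)-5-ethenyl-6,6-dimethylcyclohex-2-en-1-one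
Product: 15 (3R)-3-ethenyl-2,2,6-trimethylcyclohexan-1-one (mixture of C6 epimers), via potassium enolate 14 (not isolated)
Conditions: KBH(s-Bu)3, THF, −78 °C; then MeI, −78 °C → 0 °C
Reagents that add atoms: iodomethane, CI; KBH(s-Bu)3, [K+].CCC(C)[BH-](C(C)CC)C(C)CC (potassium of 14 only)
Why: Reductive alkylation of an enone: the bulky borohydride adds hydride 1,4 to the β-unsubstituted cyclohexenone whose carbonyl is shielded by the gem-dimethyl group, the isolated vinyl group is inert, and the regiodefined enolate is C-methylated at C5; the new methyl-bearing centre is uncontrolled and is erased in step 8.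

Step 8
Reactants: 15 (3R)-3-ethenyl-2,2,6-trimethylcyclohexan-1-one
Product: 17 (5R)-5-ethenyl-2,6,6-trimethylcyclohex-1-en-1-yl trifluoromethanesulfonate, via lithium enolate 16 (not isolated)
Conditions: LiN(i-Pr)2, THF, −78 °C → 0 °C; PhNTf2, 0 °C → rt
Reagents that add atoms: N-phenylbis(trifluoromethanesulfonimide), O=S(=O)(N(c1ccccc1)S(=O)(=O)C(F)(F)F)C(F)(F)F; LiN(i-Pr)2, [Li+].CC(C)[N-]C(C)C (lithium of 16 only)
Why: Enol triflate formation is regiospecific because only C5 carries an α-hydrogen (C1 is quaternary), so deprotonation and O-sulfonylation give the tetrasubstituted C5=C6 enol triflate and merge both methyl epimers.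

Step 9
Reactants: 17 (5R)-5-ethenyl-2,6,6-trimethylcyclohex-1-en-1-yl trifluoromethanesulfonate
Product: 19 (5R)-5-(2-hydroxyethyl)-2,6,6-trimethylcyclohex-1-en-1-yl trifluoromethanesulfonate, via alkylborane 18 (not isolated)
Conditions: 9-BBN, THF, 0 °C → rt; then NaBO3·4H2O, H2O, rt
Reagents that add atoms: 9-borabicyclo[3.3.1]nonane, B1C2CCCC1CCC2 (boron of 18 only); sodium perborate NaBO3·4H2O, [Na+].[Na+].O[B-]1(O)OO[B-](O)(O)OO1 (oxygen of 19)
Why: Hydroboration–oxidation: 9-BBN adds anti-Markovnikov to the monosubstituted vinyl group and ignores the electron-poor tetrasubstituted enol triflate, and the mild perborate oxidation with retention spares the triflate, so Cb becomes the carbinol carbon.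

Step 10
Reactants: 19 (5R)-5-(2-hydroxyethyl)-2,6,6-trimethylcyclohex-1-en-1-yl trifluoromethanesulfonate
Product: 20 (5R)-2,6,6-trimethyl-5-(2-oxoethyl)cyclohex-1-en-1-yl trifluoromethanesulfonate
Conditions: Dess–Martin periodinane, CH2Cl2, 0 °C → rt
Reagents that add atoms: none
Why: Dess–Martin oxidation converts the primary alcohol to the aldehyde under neutral conditions without over-oxidation, and C2 is β to the new carbonyl and cannot epimerise.

Step 11
Reactants: 20 (5R)-2,6,6-trimethyl-5-(2-oxoethyl)cyclohex-1-en-1-yl trifluoromethanesulfonate; 21 ethyl 2-(triphenyl-λ5-phosphanylidene)propanoate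
Product: 22 ethyl (2E)-2-methyl-4-[(1R)-2,2,4-trimethyl-3-{[(trifluoromethyl)sulfonyl]oxy}cyclohex-3-en-1-yl]but-2-enoate
Conditions: CH2Cl2, rt → 40 °C
Reagents that add atoms: none
Why: Wittig olefination with a stabilised ylide forms the Cb=C bond with the ester trans to the chain, which is the (E) geometry of the target side chain, and the salt-free neutral conditions keep the triflate.

Step 12
Reactants: 22 ethyl (2E)-2-methyl-4-[(1R)-2,2,4-trimethyl-3-{[(trifluoromethyl)sulfonyl]oxy}cyclohex-3-en-1-yl]but-2-enoate; 23 but-3-en-2-one (methyl vinyl ketone)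
Product: 24 ethyl (2E)-2-methyl-4-{(1R)-2,2,4-trimethyl-3-[(1E)-3-oxobut-1-en-1-yl]cyclohex-3-en-1-yl}but-2-enoate
Conditions: Pd(OAc)2 (5 mol %), PPh3, Et3N, DMF, 70 °C
Reagents that add atoms: none
Why: Mizoroki–Heck reaction: oxidative addition of the enol triflate to zerovalent palladium, syn-insertion of the enone at its unsubstituted terminus and syn-β-hydride elimination give the (E)-dienone (C6–C7 bond), while the trisubstituted side-chain enoate is too hindered to compete and cannot be reached intramolecularly without a bridgehead alkene.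

Step 13
Reactants: 24 ethyl (2E)-2-methyl-4-{(1R)-2,2,4-trimethyl-3-[(1E)-3-oxobut-1-en-1-yl]cyclohex-3-en-1-yl}but-2-enoate; 25 diethyl (cyanomethyl)phosphonate
Product: 26 ethyl (2E)-4-{(1R)-3-[(1E,3E)-4-cyano-3-methylbuta-1,3-dien-1-yl]-2,2,4-trimethylcyclohex-3-en-1-yl}-2-methylbut-2-enoate
Conditions: NaH, THF, 0 °C (25 first); then 24, 0 °C → rt
Reagents that add atoms: none
Why: Horner–Wadsworth–Emmons olefination of the methyl dienone with the cyanomethylphosphonate carbanion is the standard route from ionone-type ketones to C15 nitriles; the (E) geometry at C9=C10 should predominate, any (Z) isomer is to be removed by chromatography after step 14, and the ester is inert to the weakly basic carbanion.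

Step 14
Reactants: 26 ethyl (2E)-4-{(1R)-3-[(1E,3E)-4-cyano-3-methylbuta-1,3-dien-1-yl]-2,2,4-trimethylcyclohex-3-en-1-yl}-2-methylbut-2-enoate
Product: 27 (2E,4E)-5-{(5R)-5-[(2E)-4-hydroxy-3-methylbut-2-en-1-yl]-2,6,6-trimethylcyclohex-1-en-1-yl}-3-methylpenta-2,4-dienal
Conditions: i-Bu2AlH (4.5 equiv), CH2Cl2, −78 °C → −40 °C; then aq KNaC4H4O6, rt
Reagents that add atoms: water, O (oxygen of the aldehyde)
Why: i-Bu2AlH reduction adds one hydride to the nitrile to give an N-aluminoimine that is hydrolysed to the aldehyde on work-up, and in the same operation reduces the enoate 1,2 to the allylic alcohol, without touching the alkenes or C2.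

Step 15
Reactants: 27 (2E,4E)-5-{(5R)-5-[(2E)-4-hydroxy-3-methylbut-2-en-1-yl]-2,6,6-trimethylcyclohex-1-en-1-yl}-3-methylpenta-2,4-dienal
Product: 28 (2E,4E)-5-{(5R)-5-[(2E)-4-{[tert-butyl(dimethyl)silyl]oxy}-3-methylbut-2-en-1-yl]-2,6,6-trimethylcyclohex-1-en-1-yl}-3-methylpenta-2,4-dienal
Conditions: TBSCl, imidazole, DMF, 0 °C → rt
Reagents that add atoms: tert-butyl(chloro)dimethylsilane, CC(C)(C)[Si](C)(C)Cl
Why: Silylation of the primary allylic alcohol (silyl ether protection) removes the only acidic proton before the base-mediated coupling and is inert to the dienal.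

Step 16
Reactants: 29 (2E,4E,6E)-2,7-dimethylocta-2,4,6-trienedial
Product: 30 (2E,4E,6E)-2,7-dimethylocta-2,4,6-triene-1,8-diol
Conditions: NaBH4, MeOH/THF, 0 °C
Reagents that add atoms: none
Why: Borohydride 1,2-reduction of the two conjugated aldehydes gives the bis-allylic diol without touching the triene.

Step 17
Reactants: 30 (2E,4E,6E)-2,7-dimethylocta-2,4,6-triene-1,8-diol
Product: 31 (2E,4E,6E)-1,8-dibromo-2,7-dimethylocta-2,4,6-triene
Conditions: PBr3, pyridine (cat.), Et2O, −10 °C, dark
Reagents that add atoms: phosphorus tribromide, BrP(Br)Br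
Why: Bromination of primary allylic alcohols with PBr3 proceeds by substitution at the primary carbon, and low temperature and exclusion of light preserve the triene geometry of this sensitive dibromide, which is used at once.

Step 18
Reactants: 31 (2E,4E,6E)-1,8-dibromo-2,7-dimethylocta-2,4,6-triene
Product: 32 tetraethyl [(2E,4E,6E)-2,7-dimethylocta-2,4,6-triene-1,8-diyl]bis(phosphonate)
Conditions: P(OEt)3, neat, 110 °C, EtBr distilled off
Reagents that add atoms: triethyl phosphite, CCOP(OCC)OCC
Why: Michaelis–Arbuzov reaction of the two primary allylic bromides with triethyl phosphite gives the bis-phosphonate, driven by loss of volatile bromoethane.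

Step 19
Reactants: 28 (2E,4E)-5-{(5R)-5-[(2E)-4-{[tert-butyl(dimethyl)silyl]oxy}-3-methylbut-2-en-1-yl]-2,6,6-trimethylcyclohex-1-en-1-yl}-3-methylpenta-2,4-dienal (2 equiv); 32 tetraethyl [(2E,4E,6E)-2,7-dimethylocta-2,4,6-triene-1,8-diyl]bis(phosphonate)
Product: 34 (2R,2'R)-2,2'-bis[(2E)-4-{[tert-butyl(dimethyl)silyl]oxy}-3-methylbut-2-en-1-yl]-β,β-carotene, via monophosphonate 33 (not isolated)
Conditions: KOt-Bu, THF, −20 °C (32 first); then 28, −20 °C → rt, Ar, dark
Reagents that add atoms: none
Why: Twofold Horner–Wadsworth–Emmons olefination of the allylic bis-phosphonate carbanion with the C15 dienal forms the C11=C12 and C11'=C12' bonds, should give the (E) geometry typical of allylic phosphonates with enals, and leaves the silyl ethers and the remote C2 centres unaffected.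

Step 20
Reactants: 34 (2R,2'R)-2,2'-bis[(2E)-4-{[tert-butyl(dimethyl)silyl]oxy}-3-methylbut-2-en-1-yl]-β,β-carotene
Product: 35 (2R,2'R)-2,2'-bis[(2E)-4-hydroxy-3-methylbut-2-en-1-yl]-β,β-carotene (all-E), the target
Conditions: n-Bu4NF, THF, 0 °C → rt, dark; crystallisation
Reagents that add atoms: none
Why: Fluoride-mediated desilylation cleaves both primary silyl ethers under conditions that the polyene tolerates, and crystallisation should deliver the all-E diol.

Compound list
1 | (2E)-penta-2,4-dien-1-ol | C=C/C=C/CO | starting material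
2 | 2-methylpropanoyl chloride (isobutyryl chloride) | CC(C)C(=O)Cl | starting material
3 | (2E)-penta-2,4-dien-1-yl 2-methylpropanoate | CC(C)C(=O)OC/C=C/C=C | intermediate
4 | lithium 2-methyl-1-[(2E)-penta-2,4-dien-1-yloxy]prop-1-en-1-olate | [Li+].[O-]C(OC/C=C/C=C)=C(C)C | intermediate
5 | trimethyl({2-methyl-1-[(2E)-penta-2,4-dien-1-yloxy]prop-1-en-1-yl}oxy)silane | CC(C)=C(O[Si](C)(C)C)OC/C=C/C=C | intermediate
6 | trimethylsilyl 3-ethenyl-2,2-dimethylpent-4-enoate | C=CC(C=C)C(C)(C)C(=O)O[Si](C)(C)C | intermediate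
7 | 3-ethenyl-2,2-dimethylpent-4-enoic acid | C=CC(C=C)C(C)(C)C(=O)O | intermediate
8 | 3-ethenyl-2,2-dimethylpent-4-enoyl chloride | C=CC(C=C)C(C)(C)C(=O)Cl | intermediate
9 | 3-ethenyl-N-methoxy-N,2,2-trimethylpent-4-enamide | C=CC(C=C)C(C)(C)C(=O)N(C)OC | intermediate
10 | allylmagnesium bromide | C=CC[Mg]Br | starting material
11 | 6-ethenyl-5,5-dimethylocta-1,7-dien-4-one | C=CCC(=O)C(C)(C)C(C=C)C=C | intermediate
12 | (5S)-5-ethenyl-6,6-dimethylcyclohex-3-en-1-one | C=C[C@H]1C=CCC(=O)C1(C)C | intermediate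
13 | (5R)-5-ethenyl-6,6-dimethylcyclohex-2-en-1-one | O=C1C=CC[C@H](C=C)C1(C)C | intermediate
14 | potassium (5R)-5-ethenyl-6,6-dimethylcyclohex-1-en-1-olate | [K+].[O-]C1=CCC[C@H](C=C)C1(C)C | intermediate
15 | (3R)-3-ethenyl-2,2,6-trimethylcyclohexan-1-one (C6 epimers) | CC1CC[C@H](C=C)C(C)(C)C1=O | intermediate
16 | lithium (5R)-5-ethenyl-2,6,6-trimethylcyclohex-1-en-1-olate | [Li+].[O-]C1=C(C)CC[C@H](C=C)C1(C)C | intermediate
17 | (5R)-5-ethenyl-2,6,6-trimethylcyclohex-1-en-1-yl trifluoromethanesulfonate | CC1=C(OS(=O)(=O)C(F)(F)F)C(C)(C)[C@@H](C=C)CC1 | intermediate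
18 | (5S)-5-[2-(9-borabicyclo[3.3.1]nonan-9-yl)ethyl]-2,6,6-trimethylcyclohex-1-en-1-yl trifluoromethanesulfonate | CC1=C(OS(=O)(=O)C(F)(F)F)C(C)(C)[C@@H](CCB2C3CCCC2CCC3)CC1 | intermediate
19 | (5R)-5-(2-hydroxyethyl)-2,6,6-trimethylcyclohex-1-en-1-yl trifluoromethanesulfonate | CC1=C(OS(=O)(=O)C(F)(F)F)C(C)(C)[C@@H](CCO)CC1 | intermediate
20 | (5R)-2,6,6-trimethyl-5-(2-oxoethyl)cyclohex-1-en-1-yl trifluoromethanesulfonate | CC1=C(OS(=O)(=O)C(F)(F)F)C(C)(C)[C@@H](CC=O)CC1 | intermediate
21 | ethyl 2-(triphenyl-λ5-phosphanylidene)propanoate | CCOC(=O)C(C)=P(c1ccccc1)(c1ccccc1)c1ccccc1 | starting material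
22 | ethyl (2E)-2-methyl-4-[(1R)-2,2,4-trimethyl-3-{[(trifluoromethyl)sulfonyl]oxy}cyclohex-3-en-1-yl]but-2-enoate | CC1=C(OS(=O)(=O)C(F)(F)F)C(C)(C)[C@@H](C/C=C(\C)C(=O)OCC)CC1 | intermediate
23 | but-3-en-2-one (methyl vinyl ketone) | C=CC(C)=O | starting material
24 | ethyl (2E)-2-methyl-4-{(1R)-2,2,4-trimethyl-3-[(1E)-3-oxobut-1-en-1-yl]cyclohex-3-en-1-yl}but-2-enoate | CC1=C(/C=C/C(C)=O)C(C)(C)[C@@H](C/C=C(\C)C(=O)OCC)CC1 | intermediate
25 | diethyl (cyanomethyl)phosphonate | CCOP(=O)(CC#N)OCC | starting material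
26 | ethyl (2E)-4-{(1R)-3-[(1E,3E)-4-cyano-3-methylbuta-1,3-dien-1-yl]-2,2,4-trimethylcyclohex-3-en-1-yl}-2-methylbut-2-enoate | CC1=C(/C=C/C(C)=C/C#N)C(C)(C)[C@@H](C/C=C(\C)C(=O)OCC)CC1 | intermediate
27 | (2E,4E)-5-{(5R)-5-[(2E)-4-hydroxy-3-methylbut-2-en-1-yl]-2,6,6-trimethylcyclohex-1-en-1-yl}-3-methylpenta-2,4-dienal | CC1=C(/C=C/C(C)=C/C=O)C(C)(C)[C@@H](C/C=C(\C)CO)CC1 | intermediate
28 | (2E,4E)-5-{(5R)-5-[(2E)-4-{[tert-butyl(dimethyl)silyl]oxy}-3-methylbut-2-en-1-yl]-2,6,6-trimethylcyclohex-1-en-1-yl}-3-methylpenta-2,4-dienal | CC1=C(/C=C/C(C)=C/C=O)C(C)(C)[C@@H](C/C=C(\C)CO[Si](C)(C)C(C)(C)C)CC1 | intermediate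
29 | (2E,4E,6E)-2,7-dimethylocta-2,4,6-trienedial | O=C/C(C)=C/C=C/C=C(C)/C=O | starting material
30 | (2E,4E,6E)-2,7-dimethylocta-2,4,6-triene-1,8-diol | OC/C(C)=C/C=C/C=C(C)/CO | intermediate
31 | (2E,4E,6E)-1,8-dibromo-2,7-dimethylocta-2,4,6-triene | BrC/C(C)=C/C=C/C=C(C)/CBr | intermediate
32 | tetraethyl [(2E,4E,6E)-2,7-dimethylocta-2,4,6-triene-1,8-diyl]bis(phosphonate) | CCOP(=O)(OCC)C/C(C)=C/C=C/C=C(C)/CP(=O)(OCC)OCC | intermediate
33 | diethyl [(2E,4E,6E,8E,10E,12E)-13-{(5R)-5-[(2E)-4-{[tert-butyl(dimethyl)silyl]oxy}-3-methylbut-2-en-1-yl]-2,6,6-trimethylcyclohex-1-en-1-yl}-2,7,11-trimethyltrideca-2,4,6,8,10,12-hexaen-1-yl]phosphonate | CC1=C(/C=C/C(C)=C/C=C/C(C)=C/C=C/C=C(C)/CP(=O)(OCC)OCC)C(C)(C)[C@@H](C/C=C(\C)CO[Si](C)(C)C(C)(C)C)CC1 | intermediate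
34 | (2R,2'R)-2,2'-bis[(2E)-4-{[tert-butyl(dimethyl)silyl]oxy}-3-methylbut-2-en-1-yl]-β,β-carotene (all-E) | CC1=C(/C=C/C(C)=C/C=C/C(C)=C/C=C/C=C(C)/C=C/C=C(C)/C=C/C2=C(C)CC[C@H](C/C=C(\C)CO[Si](C)(C)C(C)(C)C)C2(C)C)C(C)(C)[C@@H](C/C=C(\C)CO[Si](C)(C)C(C)(C)C)CC1 | intermediate
35 | (2R,2'R)-2,2'-bis[(2E)-4-hydroxy-3-methylbut-2-en-1-yl]-β,β-carotene (all-E) | CC1=C(/C=C/C(C)=C/C=C/C(C)=C/C=C/C=C(C)/C=C/C=C(C)/C=C/C2=C(C)CC[C@H](C/C=C(\C)CO)C2(C)C)C(C)(C)[C@@H](C/C=C(\C)CO)CC1 | target

Total step count: 20 steps. Longest linear sequence: 17 steps (steps 1 to 15, then 19 and 20); steps 16 to 18 form the C10 branch.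

Steps most likely to fail

Step 5. The catalyst may discriminate poorly between the two enantiotopic vinyl groups, or be slowed by coordination of the C6 carbonyl to molybdenum. The fallback leaves the route at 9 and returns at 12; it sets C2 from a carbinol centre instead of from the catalyst. Amide 9 is reduced with i-Bu2AlH (THF, −78 °C) to 3-ethenyl-2,2-dimethylpent-4-enal F1. Brown allylation with (Ipc)2B(CH2CH=CH2) made from (−)-α-pinene (Et2O, −78 °C; then NaOH, H2O2) should give (4R)-6-ethenyl-5,5-dimethylocta-1,7-dien-4-ol F2. Ring-closing metathesis with the second-generation Grubbs catalyst RuCl2(CHPh)(H2IMes)(PCy3) (CH2Cl2, 40 °C) then chooses between diastereotopic vinyl groups under control of the carbinol centre. The closure that places hydroxyl and vinyl both pseudo-equatorial is expected and leads to (1R,5S)-5-ethenyl-6,6-dimethylcyclohex-3-en-1-ol F3, which is purified by chromatography. Dess–Martin oxidation of the alcohol gives 12.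

Step 7. C-methylation of the borane-associated enolate may be sluggish or repeated, or 1,2-reduction may compete. The fallback leaves the route at 12 and returns at 17; the methyl group is introduced before the reduction. Ketone 12 is deprotonated with LiN(i-Pr)2 (THF, −78 °C) and the dienolate is methylated at its α-carbon with MeI to (5S)-5-ethenyl-2,6,6-trimethylcyclohex-3-en-1-one F4 (C2 epimers). DBU (CH2Cl2, rt) moves the double bond into conjugation to give (5R)-5-ethenyl-2,6,6-trimethylcyclohex-2-en-1-one F5. Conjugate reduction with LiBH(s-Bu)3 (THF, −78 °C) generates enolate 16 directly, and trapping with PhNTf2 gives 17.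

Step 13. Geometric control at the new trisubstituted C9=C10 bond may be poor; the same detour also bypasses the Heck reaction of step 12 on the hindered triflate. The fallback leaves the route at 22 and returns at 28; the C7–C11 unit is brought in with fixed geometry by cross-coupling. Ester 22 is reduced with i-Bu2AlH (CH2Cl2, −78 °C) to (5R)-5-[(2E)-4-hydroxy-3-methylbut-2-en-1-yl]-2,6,6-trimethylcyclohex-1-en-1-yl trifluoromethanesulfonate F6. Silylation (TBSCl, imidazole, DMF) gives (5R)-5-[(2E)-4-{[tert-butyl(dimethyl)silyl]oxy}-3-methylbut-2-en-1-yl]-2,6,6-trimethylcyclohex-1-en-1-yl trifluoromethanesulfonate F7. The coupling partner is (2E,4E)-3-methyl-5-(tributylstannyl)penta-2,4-dien-1-ol F8, made by PdCl2(PPh3)2-catalysed hydrostannylation of commercial (2E)-3-methylpent-2-en-4-yn-1-ol with Bu3SnH. Stille coupling of the triflate with this stannane (Pd2(dba)3, AsPh3, NMP, 50 °C) gives (2E,4E)-5-{(5R)-5-[(2E)-4-{[tert-butyl(dimethyl)silyl]oxy}-3-methylbut-2-en-1-yl]-2,6,6-trimethylcyclohex-1-en-1-yl}-3-methylpenta-2,4-dien-1-ol F9. MnO2 (CH2Cl2, rt) oxidises the dienol to 28.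

Further compounds
F1 | step 5 | 3-ethenyl-2,2-dimethylpent-4-enal | C=CC(C=C)C(C)(C)C=O
F2 | step 5 | (4R)-6-ethenyl-5,5-dimethylocta-1,7-dien-4-ol | C=CC[C@@H](O)C(C)(C)C(C=C)C=C
F3 | step 5 | (1R,5S)-5-ethenyl-6,6-dimethylcyclohex-3-en-1-ol | C=C[C@H]1C=CC[C@@H](O)C1(C)C
F4 | step 7 | (5S)-5-ethenyl-2,6,6-trimethylcyclohex-3-en-1-one (C2 epimers) | CC1C=C[C@H](C=C)C(C)(C)C1=O
F5 | step 7 | (5R)-5-ethenyl-2,6,6-trimethylcyclohex-2-en-1-one | CC1=CC[C@H](C=C)C(C)(C)C1=O
F6 | step 13 | (5R)-5-[(2E)-4-hydroxy-3-methylbut-2-en-1-yl]-2,6,6-trimethylcyclohex-1-en-1-yl trifluoromethanesulfonate | CC1=C(OS(=O)(=O)C(F)(F)F)C(C)(C)[C@@H](C/C=C(\C)CO)CC1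
F7 | step 13 | (5R)-5-[(2E)-4-{[tert-butyl(dimethyl)silyl]oxy}-3-methylbut-2-en-1-yl]-2,6,6-trimethylcyclohex-1-en-1-yl trifluoromethanesulfonate | CC1=C(OS(=O)(=O)C(F)(F)F)C(C)(C)[C@@H](C/C=C(\C)CO[Si](C)(C)C(C)(C)C)CC1
F8 | step 13 | (2E,4E)-3-methyl-5-(tributylstannyl)penta-2,4-dien-1-ol | CCCC[Sn](CCCC)(CCCC)/C=C/C(C)=C/CO
F9 | step 13 | (2E,4E)-5-{(5R)-5-[(2E)-4-{[tert-butyl(dimethyl)silyl]oxy}-3-methylbut-2-en-1-yl]-2,6,6-trimethylcyclohex-1-en-1-yl}-3-methylpenta-2,4-dien-1-ol | CC1=C(/C=C/C(C)=C/CO)C(C)(C)[C@@H](C/C=C(\C)CO[Si](C)(C)C(C)(C)C)CC1
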